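**Retrosynthetic overview**
1. Last bond: C(sp3)–C(sp2) to the (Z)-2-methylallyl alcohol, by nickel/photoredox decarboxylative alkenylation of a C3-acid arm with (Z)-3-iodo-2-methylprop-2-en-1-ol.
2. Key bond: the central C–C bond of the three-carbon linker between the two stereocentres, by a photoredox decarboxylative, denitrogenative coupling of a lactone-derived carboxylate (hydroxymethyl half) with an aldehyde tosylhydrazone (acetate half).
3. Both stereocentres come from epichlorohydrin via the malonate cyclopropane-lactone: (S)-epichlorohydrin gives the acetate-bearing centre (cyclopropane opened by a malonate), (R)-epichlorohydrin gives the hydroxymethyl centre (opened by a vinyl cuprate).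
4. The butenolide is bought as 3-bromofuran-2(5H)-one and joined to the allyl arm by B-alkyl Suzuki coupling before the key step.
5. Ring order: bicyclic cyclopropane-lactones (steps 1, 5), then monocyclic γ-lactones (2, 6), butenolide attached (7), one lactone reduced and opened (3, 4), the other consumed as CO2 in the key step (8), where the butenolide is opened and re-closed; no ring is formed afterwards.

Assumption: the target is taken exactly as drawn in the SMILES (Z alkene, 2R,6S on the nonyl acetate chain), and operations run in one flask without isolation are counted as one step.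

Step 1
Reactants: 1 (S)-epichlorohydrin; 2 diethyl malonate
Product: 3 ethyl (1R,5S)-2-oxo-3-oxabicyclo[3.1.0]hexane-1-carboxylate
Conditions: NaOEt (1.05 equiv), EtOH, 0 °C → reflux, 20 h
Reagents that add atoms: none
Why: Tandem alkylation/cyclopropanation/lactonization: the malonate anion opens the epoxide at CH2, the alkoxide re-closes onto CH2Cl, and 3-exo-tet C-alkylation with inversion at the former epoxide CH followed by lactonization gives the cis-fused lactone, so the bought (S) centre sets C5 (S) and thereby C1 (R).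

Step 2
Reactants: 3 ethyl (1R,5S)-2-oxo-3-oxabicyclo[3.1.0]hexane-1-carboxylate; 4 tert-butyl ethyl malonate
Product: 6 tert-butyl 3-[(3S)-5-oxotetrahydrofuran-3-yl]propanoate, via triester adduct 5 (not isolated)
Conditions: 4 (1.5 equiv), NaH (1.0 equiv), DMSO, 25 → 60 °C; then NH4Cl (1.0 equiv), LiCl, H2O, 140 °C (one pot)
Reagents that add atoms: none
Why: Homoconjugate (homo-Michael) addition of the malonate anion at the CH2 of the doubly activated cyclopropane, then Krapcho dealkoxycarbonylation, which removes both ethyl esters by SN2 at ethyl but cannot touch the tert-butyl ester; the stereocentre is not involved.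

Step 3
Reactants: 6 tert-butyl 3-[(3S)-5-oxotetrahydrofuran-3-yl]propanoate
Product: 7 tert-butyl 3-[(3S)-5-hydroxytetrahydrofuran-3-yl]propanoate (lactol, anomer mixture)
Conditions: iBu2AlH (1.1 equiv), CH2Cl2, −78 °C; aq. KNaC4H4O6 work-up
Reagents that add atoms: none
Why: Partial reduction of a γ-lactone to the lactol: the aluminium hemiacetal is stable at −78 °C and the hindered tert-butyl ester is reduced far more slowly.

Step 4
Reactants: 7 tert-butyl 3-[(3S)-5-hydroxytetrahydrofuran-3-yl]propanoate
Product: 9 tert-butyl (4S)-4-(acetoxymethyl)-6-[2-(4-methylbenzenesulfonyl)hydrazinylidene]hexanoate, via hydroxy hydrazone 8 (not isolated)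
Conditions: TsNHNH2 (1.0 equiv), 4 Å MS, THF, 40 °C; then Ac2O (1.1 equiv), pyridine, 0 °C (one pot)
Reagents that add atoms: 4-methylbenzenesulfonohydrazide (Cc1ccc(cc1)S(=O)(=O)NN); acetic anhydride (CC(=O)OC(C)=O)
Why: Hydrazone condensation of the latent aldehyde opens the lactol and frees the primary alcohol, which is O-acetylated faster than the weakly nucleophilic sulfonylhydrazone N–H reacts.

Step 5
Reactants: 10 (R)-epichlorohydrin; 2 diethyl malonate
Product: 11 ethyl (1S,5R)-2-oxo-3-oxabicyclo[3.1.0]hexane-1-carboxylate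
Conditions: NaOEt (1.05 equiv), EtOH, 0 °C → reflux, 20 h
Reagents that add atoms: none
Why: Same tandem alkylation/cyclopropanation/lactonization as in step 1; the bought (R) centre gives (1S,5R).

Step 6
Reactants: 11 ethyl (1S,5R)-2-oxo-3-oxabicyclo[3.1.0]hexane-1-carboxylate
Product: 13 (4R)-4-(prop-2-en-1-yl)dihydrofuran-2(3H)-one, via allyl lactone ester 12 (not isolated)
Conditions: CH2=CHMgBr (1.3 equiv), CuBr·SMe2 (10 mol %), THF, −40 → −20 °C; then aq. NH4Cl (1.3 equiv), DMSO, LiCl, distil off THF, 140 °C (one pot)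
Reagents that add atoms: vinylmagnesium bromide, CH2=CHMgBr (C=C[Mg]Br)
Why: Copper-catalysed Grignard homoconjugate opening at the cyclopropane CH2 (the way this lactone is opened by ethyl Grignard reagents) followed by Krapcho de-ethoxycarbonylation; the stereocentre keeps its configuration.

Step 7
Reactants: 13 (4R)-4-(prop-2-en-1-yl)dihydrofuran-2(3H)-one; 14 3-bromofuran-2(5H)-one
Product: 16 (4R)-4-[3-(2-oxo-2,5-dihydrofuran-3-yl)propyl]dihydrofuran-2(3H)-one, via B-alkyl-9-BBN adduct 15 (not isolated)
Conditions: 9-BBN-H (1.2 equiv), THF, 0 → 25 °C; then 14 (1.3 equiv), Pd(dppf)Cl2 (5 mol %), AsPh3 (10 mol %), K3PO4 (3 M aq., 2 equiv), DMF, 25 °C; 1 M HCl work-up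
Reagents that add atoms: none
Why: Anti-Markovnikov hydroboration of the terminal alkene and B-alkyl Suzuki–Miyaura coupling with the α-bromo butenolide (oxidative addition of zerovalent palladium into the vinyl C–Br bond) attach the intact butenolide through a (CH2)3 tether.

Step 8
Reactants: 16 (4R)-4-[3-(2-oxo-2,5-dihydrofuran-3-yl)propyl]dihydrofuran-2(3H)-one; 9 tert-butyl (4S)-4-(acetoxymethyl)-6-[2-(4-methylbenzenesulfonyl)hydrazinylidene]hexanoate
Product: 19 tert-butyl (4R,8S)-4-(acetoxymethyl)-8-(hydroxymethyl)-11-(2-oxo-2,5-dihydrofuran-3-yl)undecanoate, via dicesium dicarboxylate 17 (not isolated), via cesium hydroxy-enoate 18 (not isolated)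
Conditions: 16 (1.5 equiv), CsOH·H2O (3.0 equiv), THF/H2O, 0 → 25 °C, evaporate; then 9 (1.0 equiv), 4CzIPN (2 mol %), degassed DMSO/H2O 5:1, 450 nm LEDs, 25 °C; then 1 M HCl to pH 2, 25 °C
Reagents that add atoms: none
Why: Proposed new method: a photoredox decarboxylative, denitrogenative C(sp3)–C(sp3) coupling in which a lactone is the latent primary alkyl radical and an aldehyde N-tosylhydrazone is the latent CH2 electrophile – excited 4CzIPN oxidises the saturated carboxylate of 17 (the conjugated enoate carboxylate is harder to oxidise and gives no stable radical), CO2 loss gives the primary radical next to the untouched hydroxymethyl stereocentre, this nucleophilic radical adds to the C=N carbon of 9, the hydrazinyl radical is reduced by the 4CzIPN radical anion (closing the cycle), sulfinate is expelled, the monoalkyl diazene loses N2 to leave the central CH2, and acidification re-closes the butenolide; the closest known reaction types are the reductive coupling of aldehyde tosylhydrazones with alkyllithiums (addition, sulfinate loss, N2 loss), the boronic acid/tosylhydrazone reductive coupling, decarboxylative Giese additions and radical additions to C=N acceptors; no stereocentre is formed or broken.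

Step 9
Reactants: 19 tert-butyl (4R,8S)-4-(acetoxymethyl)-8-(hydroxymethyl)-11-(2-oxo-2,5-dihydrofuran-3-yl)undecanoate
Product: 20 (4R,8S)-4-(acetoxymethyl)-8-(hydroxymethyl)-11-(2-oxo-2,5-dihydrofuran-3-yl)undecanoic acid
Conditions: CF3CO2H/CH2Cl2 1:4, 0 → 25 °C; aqueous work-up
Reagents that add atoms: none
Why: Acidolysis of the tert-butyl ester (E1 loss of isobutene) frees the acid without touching acetate, alcohol or butenolide.

Step 10
Reactants: 21 propargyl alcohol
Product: 23 (2Z)-3-iodo-2-methylprop-2-en-1-ol, via magnesacycle 22 (not isolated)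
Conditions: MeMgBr (2.5 equiv), CuI (10 mol %), THF, −10 → 25 °C; then I2 (1.2 equiv), −10 °C; 1 M HCl work-up
Reagents that add atoms: methylmagnesium bromide, MeMgBr (C[Mg]Br); iodine (II)
Why: Copper-catalysed anti-carbomagnesiation of the propargylic alkoxide gives the five-membered magnesacycle, and iodinolysis with retention places iodine cis to CH2OH (Z).

Step 11
Reactants: 20 (4R,8S)-4-(acetoxymethyl)-8-(hydroxymethyl)-11-(2-oxo-2,5-dihydrofuran-3-yl)undecanoic acid; 23 (2Z)-3-iodo-2-methylprop-2-en-1-ol
Product: 24 (2R,6S)-2-[(3Z)-5-hydroxy-4-methylpent-3-en-1-yl]-6-(hydroxymethyl)-9-(2-oxo-2,5-dihydrofuran-3-yl)nonyl acetate (CNP0325245.2)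
Conditions: 23 (2.0 equiv), [Ir(dF(CF3)ppy)2(dtbbpy)]PF6 (2 mol %), NiCl2·glyme (10 mol %), dtbbpy (12 mol %), Cs2CO3 (1.0 equiv), degassed DMSO, 450 nm LEDs, 25 °C
Reagents that add atoms: none
Why: Nickel/photoredox decarboxylative alkenylation: the excited iridium complex oxidises the carboxylate, the primary radical is captured by the divalent alkenylnickel species formed by oxidative addition of zerovalent nickel to 23, and reductive elimination forms the C(sp3)–C(sp2) bond with retention of the Z geometry; no stereocentre is touched.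

Note on descriptors: no bond to either stereocentre is made or broken after steps 1 and 5. The changes from 9 (4S) and 16 (4R) to 19 (4R,8S) arise only from changed CIP priorities.

**Compound list**
1 | (S)-epichlorohydrin | ClC[C@@H]1CO1 | starting material
2 | diethyl malonate | CCOC(=O)CC(=O)OCC | starting material
3 | ethyl (1R,5S)-2-oxo-3-oxabicyclo[3.1.0]hexane-1-carboxylate | O=C1OC[C@H]2C[C@@]12C(=O)OCC | intermediate
4 | tert-butyl ethyl malonate | CCOC(=O)CC(=O)OC(C)(C)C | starting material
5 | ethyl (4S)-4-[3-tert-butoxy-2-(ethoxycarbonyl)-3-oxopropyl]-2-oxotetrahydrofuran-3-carboxylate (epimers at C3 and at the malonate carbon) | O=C1OC[C@@H](CC(C(=O)OCC)C(=O)OC(C)(C)C)C1C(=O)OCC | intermediate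
6 | tert-butyl 3-[(3S)-5-oxotetrahydrofuran-3-yl]propanoate | O=C1C[C@H](CCC(=O)OC(C)(C)C)CO1 | intermediate
7 | tert-butyl 3-[(3S)-5-hydroxytetrahydrofuran-3-yl]propanoate (anomer mixture) | OC1C[C@H](CCC(=O)OC(C)(C)C)CO1 | intermediate
8 | tert-butyl (4S)-4-(hydroxymethyl)-6-[2-(4-methylbenzenesulfonyl)hydrazinylidene]hexanoate | OC[C@@H](CCC(=O)OC(C)(C)C)CC=NNS(=O)(=O)c1ccc(C)cc1 | intermediate
9 | tert-butyl (4S)-4-(acetoxymethyl)-6-[2-(4-methylbenzenesulfonyl)hydrazinylidene]hexanoate | CC(=O)OC[C@@H](CCC(=O)OC(C)(C)C)CC=NNS(=O)(=O)c1ccc(C)cc1 | intermediate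
10 | (R)-epichlorohydrin | ClC[C@H]1CO1 | starting material
11 | ethyl (1S,5R)-2-oxo-3-oxabicyclo[3.1.0]hexane-1-carboxylate | O=C1OC[C@@H]2C[C@]12C(=O)OCC | intermediate
12 | ethyl (4R)-2-oxo-4-(prop-2-en-1-yl)tetrahydrofuran-3-carboxylate (C3 epimers) | O=C1OC[C@H](CC=C)C1C(=O)OCC | intermediate
13 | (4R)-4-(prop-2-en-1-yl)dihydrofuran-2(3H)-one | O=C1C[C@@H](CC=C)CO1 | intermediate
14 | 3-bromofuran-2(5H)-one | O=C1OCC=C1Br | starting material
15 | (4R)-4-[3-(9-borabicyclo[3.3.1]nonan-9-yl)propyl]dihydrofuran-2(3H)-one | O=C1C[C@@H](CCCB2C3CCCC2CCC3)CO1 | intermediate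
16 | (4R)-4-[3-(2-oxo-2,5-dihydrofuran-3-yl)propyl]dihydrofuran-2(3H)-one | O=C1C[C@@H](CCCC2=CCOC2=O)CO1 | intermediate
17 | dicesium (2Z,6R)-2-(2-hydroxyethylidene)-6-(hydroxymethyl)octanedioate | [Cs+].[Cs+].[O-]C(=O)C[C@H](CO)CCC/C(C([O-])=O)=C/CO | intermediate
18 | cesium (2Z,6S,10R)-10-(acetoxymethyl)-13-tert-butoxy-2-(2-hydroxyethylidene)-6-(hydroxymethyl)-13-oxotridecanoate | [Cs+].CC(=O)OC[C@@H](CCC(=O)OC(C)(C)C)CCC[C@H](CO)CCC/C(C([O-])=O)=C/CO | intermediate
19 | tert-butyl (4R,8S)-4-(acetoxymethyl)-8-(hydroxymethyl)-11-(2-oxo-2,5-dihydrofuran-3-yl)undecanoate | CC(=O)OC[C@@H](CCC(=O)OC(C)(C)C)CCC[C@H](CO)CCCC1=CCOC1=O | intermediate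
20 | (4R,8S)-4-(acetoxymethyl)-8-(hydroxymethyl)-11-(2-oxo-2,5-dihydrofuran-3-yl)undecanoic acid | CC(=O)OC[C@@H](CCC(=O)O)CCC[C@H](CO)CCCC1=CCOC1=O | intermediate
21 | propargyl alcohol | C#CCO | starting material
22 | 4-methyl-2,5-dihydro-1,2-oxamagnesole (cyclic alkenylmagnesium alkoxide) | CC1=C[Mg]OC1 | intermediate
23 | (2Z)-3-iodo-2-methylprop-2-en-1-ol | OC/C(C)=C\I | intermediate
24 | (2R,6S)-2-[(3Z)-5-hydroxy-4-methylpent-3-en-1-yl]-6-(hydroxymethyl)-9-(2-oxo-2,5-dihydrofuran-3-yl)nonyl acetate (CNP0325245.2) | CC(=O)OC[C@@H](CC/C=C(/C)CO)CCC[C@H](CO)CCCC1=CCOC1=O | target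

**Step count**
Total steps: 11. Longest linear sequence: 7 (steps 1, 2, 3, 4, 8, 9, 11).

**Three steps most likely to fail**

Step 8 (the proposed new coupling). Risks: addition of the unactivated primary radical to the C=N bond may be slower than its reduction to the alkane, and partial deprotonation of the hydrazone by the carboxylate would open a competing oxidation path. The butenolide is installed before this step on purpose: a terminal allyl group would sit in a 5-hexenyl relationship to the central carbon, which may pass through a radical when the diazene collapses.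
The fallback uses known chemistry, sets out from 6 and 13 and comes back at 19. LiOH, then Ac2O/pyridine, opens and acetylates 6 to (3S)-3-(acetoxymethyl)-6-tert-butoxy-6-oxohexanoic acid F1. ClCO2iBu with N-methylmorpholine gives its mixed isobutyl carbonic anhydride F2, and Me3SiCHN2 gives the diazoketone tert-butyl (4S)-4-(acetoxymethyl)-7-diazo-6-oxoheptanoate F3. Wolff rearrangement (AgO2CPh, Et3N, THF/H2O) completes the Arndt–Eistert homologation to (4R)-4-(acetoxymethyl)-7-tert-butoxy-7-oxoheptanoic acid F4. NaOH (1 equiv) opens 13 to sodium (3R)-3-(hydroxymethyl)hex-5-enoate F5. Mixed Kolbe electrolysis of F4 with excess F5 (platinum electrodes, MeOH, 15 °C, constant current) gives tert-butyl (4R,8S)-4-(acetoxymethyl)-8-(hydroxymethyl)undec-10-enoate F6; neither radical has an alkene within cyclization range. Hydroboration with 9-BBN-H gives the bis(9-BBN) adduct F7, and Suzuki coupling with 14 under the conditions of step 7 gives 19.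

Step 7 (B-alkyl Suzuki coupling with the bromobutenolide). Risks: 14 and the product are base-sensitive, and transmetalation may be slow.
The fallback sets out from 13 and comes back at 16. Hydroboration with 9-BBN-H (via 15) and oxidation with NaBO3·4H2O give (4R)-4-(3-hydroxypropyl)dihydrofuran-2(3H)-one F8. I2, PPh3 and imidazole give (4R)-4-(3-iodopropyl)dihydrofuran-2(3H)-one F9. Zn dust with LiCl in THF gives iodo{3-[(3R)-5-oxotetrahydrofuran-3-yl]propyl}zinc F10. A base-free Negishi coupling with 14 (Pd(PPh3)4, THF, 25 °C) gives 16.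

Step 11 (decarboxylative alkenylation of an unactivated primary acid). Risks: the carboxylate is oxidised slowly, and C–O coupling to the alkenyl ester can compete.
The fallback sets out from 20 and comes back at 24. N-Hydroxyphthalimide and N,N'-diisopropylcarbodiimide in CH2Cl2 give the 1,3-dioxoisoindolin-2-yl ester of 20 F11. This redox-active ester is coupled with 23 by nickel-catalysed reductive cross-electrophile coupling (NiBr2·glyme, dtbbpy, Zn, DMA, 25 °C), with no photochemical oxidation step, to give 24.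

**Further compounds**
F1 | step 8 | (3S)-3-(acetoxymethyl)-6-tert-butoxy-6-oxohexanoic acid | CC(=O)OC[C@H](CC(=O)O)CCC(=O)OC(C)(C)C
F2 | step 8 | mixed isobutyl carbonic anhydride of F1 | CC(=O)OC[C@H](CC(=O)OC(=O)OCC(C)C)CCC(=O)OC(C)(C)C
F3 | step 8 | tert-butyl (4S)-4-(acetoxymethyl)-7-diazo-6-oxoheptanoate | CC(=O)OC[C@H](CC(=O)C=[N+]=[N-])CCC(=O)OC(C)(C)C
F4 | step 8 | (4R)-4-(acetoxymethyl)-7-tert-butoxy-7-oxoheptanoic acid | CC(=O)OC[C@H](CCC(=O)O)CCC(=O)OC(C)(C)C
F5 | step 8 | sodium (3R)-3-(hydroxymethyl)hex-5-enoate | [Na+].[O-]C(=O)C[C@H](CO)CC=C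
F6 | step 8 | tert-butyl (4R,8S)-4-(acetoxymethyl)-8-(hydroxymethyl)undec-10-enoate | CC(=O)OC[C@@H](CCC(=O)OC(C)(C)C)CCC[C@H](CO)CC=C
F7 | step 8 | bis(9-BBN) adduct of F6 (O-borinate and terminal C-borane) | CC(=O)OC[C@@H](CCC(=O)OC(C)(C)C)CCC[C@H](COB1C2CCCC1CCC2)CCCB1C2CCCC1CCC2
F8 | step 7 | (4R)-4-(3-hydroxypropyl)dihydrofuran-2(3H)-one | O=C1C[C@@H](CCCO)CO1
F9 | step 7 | (4R)-4-(3-iodopropyl)dihydrofuran-2(3H)-one | O=C1C[C@@H](CCCI)CO1
F10 | step 7 | iodo{3-[(3R)-5-oxotetrahydrofuran-3-yl]propyl}zinc | O=C1C[C@@H](CCC[Zn]I)CO1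
F11 | step 11 | 1,3-dioxoisoindolin-2-yl (4R,8S)-4-(acetoxymethyl)-8-(hydroxymethyl)-11-(2-oxo-2,5-dihydrofuran-3-yl)undecanoate | CC(=O)OC[C@@H](CCC(=O)ON1C(=O)c2ccccc2C1=O)CCC[C@H](CO)CCCC1=CCOC1=O
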